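**Retrosynthetic overview** (germacrane-type locants: C1 hemiketal carbon, C2–C3 methylenes, C4 ether carbon, C5=C6 enol-lactone alkene, C7=C11 butenolide alkene, C8 carbinol, C9 methylene, C10 acetoxy carbon, C12 lactone carbonyl, C13 acetoxymethyl)
1. Enabling feature: in the nine-membered ring O–C1–C10–C9–C8–C7–C6–C5–C4, the cation-stabilising hemiketal carbon C1 (on the tetrahydrofuran oxygen) lies across the ring from the anion-stabilising butenolide γ-carbon C6, and the C5=C6 alkene sits next to the ether carbon C4. The tetrahydrofuran is therefore a hydrated furan Diels–Alder adduct, and a transannular C1–C6 bond is a removable donor–acceptor bond.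
2. Last ring: the nine-membered oxacycle is unveiled by a Grob-type fragmentation of a 1,4-epoxy-bridged tetracycle (cut the temporary C1–C6 bond, expel bromide from C5, add water at C1); the C8 carbinol follows by CBS reduction.
3. The tetracycle comes from an intramolecular furan Diels–Alder reaction (forms C4–C5 and the temporary C1–C6 bond), with the C10 stereocentre steering the furan face, then hydrogenation of C2=C3.
4. The cycloaddition substrate comes from a Cu(OTf)2/bis(oxazoline) Mukaiyama aldol (C9–C10, sets C10) between a bromomethylidene-butenolide enol silane and an ynedione, then Au-catalysed furan formation; the butenolide comes from a Feist–Benary furan by photooxygenation, dehydration and bromination.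
5. Ring order: sacrificial furan → butenolide → methylfuran → temporary cyclohexenone plus 7-oxanorbornane (which already holds the tetrahydrofuran) → nine-membered oxacycle last.

Key step: step 13

Remark: the 1,4-bridged hemiketal drawn for the target is taken to be its thermodynamic ring–chain form, so C1 is set under equilibrium control.
Remark: the sense of induction in the Cu/bis(oxazoline) aldol and the CBS reduction is assigned from the usual models; the mirror-image ligand or catalyst is used if the sense proves opposite.

Step 1
Reactants: 1 pentane-2,4-dione; 2 1,3-dichloropropan-2-one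
Product: 3 1-[4-(chloromethyl)-2-methylfuran-3-yl]ethan-1-one
Conditions: pyridine, MeOH, 50 °C; then 1 M HCl, rt
Reagents that add atoms: none
Why: Feist–Benary furan synthesis: aldol addition of the diketone carbon to the ketone of 2, O-alkylation by one chloromethyl arm and acid-promoted dehydration should give the 2,3,4-trisubstituted furan with the second chloromethyl group intact.

Step 2
Reactants: 3 1-[4-(chloromethyl)-2-methylfuran-3-yl]ethan-1-one
Product: 4 (4-acetyl-5-methylfuran-3-yl)methyl acetate
Conditions: KOAc, NaI (cat.), DMF, 50 °C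
Reagents that add atoms: potassium acetate, CC(=O)[O-].[K+]
Why: SN2 displacement of the primary furylmethyl chloride by acetate (iodide-assisted) installs the C13 acetate that is carried to the target.

Step 3
Reactants: 4 (4-acetyl-5-methylfuran-3-yl)methyl acetate
Product: 5 (4-acetyl-5-hydroxy-5-methyl-2-oxo-2,5-dihydrofuran-3-yl)methyl acetate (racemic pseudo-acid)
Conditions: O2, visible light, tetraphenylporphyrin (cat.), iPr2NEt, CH2Cl2, −78 °C → rt
Reagents that add atoms: dioxygen (as singlet oxygen), O=O
Why: [4+2] addition of singlet oxygen to the furan and base-induced Kornblum–DeLaMare fragmentation of the endoperoxide at its only bridgehead C–H should place the lactone carbonyl next to the acetoxymethyl-bearing carbon; the new hemiketal centre is racemic and is destroyed in step 4.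

Step 4
Reactants: 5 (4-acetyl-5-hydroxy-5-methyl-2-oxo-2,5-dihydrofuran-3-yl)methyl acetate
Product: 6 (4-acetyl-5-methylidene-2-oxo-2,5-dihydrofuran-3-yl)methyl acetate
Conditions: MsCl, Et3N, CH2Cl2, −20 → 0 °C
Reagents that add atoms: none
Why: mesylation of the pseudo-acid hydroxyl and loss of methanesulfonate with deprotonation of the methyl group (dehydration of a γ-hydroxy-γ-methylbutenolide) should give the γ-methylidene butenolide, which is used at once.

Step 5
Reactants: 6 (4-acetyl-5-methylidene-2-oxo-2,5-dihydrofuran-3-yl)methyl acetate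
Product: 8 [(5Z)-4-acetyl-5-(bromomethylidene)-2-oxo-2,5-dihydrofuran-3-yl]methyl acetate, via dibromide 7 (not isolated)
Conditions: Br2, CH2Cl2, −40 °C; then Et3N, −40 → 0 °C
Reagents that add atoms: bromine, BrBr
Why: electrophilic bromine addition to the exocyclic enol-ester alkene and dehydrobromination of the tertiary bromide (bromination–dehydrobromination of a 5-methylidenefuranone) should give the bromomethylidene butenolide as the favoured Z isomer; the bromine is the leaving group reserved for step 13.

Step 6
Reactants: 8 [(5Z)-4-acetyl-5-(bromomethylidene)-2-oxo-2,5-dihydrofuran-3-yl]methyl acetate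
Product: 9 [(5Z)-5-(bromomethylidene)-2-oxo-4-{1-[(trimethylsilyl)oxy]ethenyl}-2,5-dihydrofuran-3-yl]methyl acetate
Conditions: TMSOTf, Et3N, CH2Cl2, 0 °C
Reagents that add atoms: trimethylsilyl trifluoromethanesulfonate, C[Si](C)(C)OS(=O)(=O)C(F)(F)F
Why: soft enolisation of the methyl ketone, the only enolisable carbonyl, gives the silyl enol ether that serves as aldol donor.

Step 7
Reactants: 10 3,3-dimethoxybutan-2-one; 11 3-bromoprop-1-yne
Product: 12 6,6-dimethoxyhept-1-yn-5-one
Conditions: LiN(iPr)2, THF, −78 °C; then 11, DMPU, −78 → −20 °C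
Reagents that add atoms: none
Why: alkylation of the lithium enolate, which can form at one position only, with propargyl bromide.

Step 8
Reactants: 12 6,6-dimethoxyhept-1-yn-5-one
Product: 13 hept-6-yne-2,3-dione
Conditions: 1 M HCl, THF, rt
Reagents that add atoms: water, O
Why: acid hydrolysis of the dimethyl ketal releases the chelating 1,2-diketone.

Step 9
Reactants: 9 [(5Z)-5-(bromomethylidene)-2-oxo-4-{1-[(trimethylsilyl)oxy]ethenyl}-2,5-dihydrofuran-3-yl]methyl acetate; 13 hept-6-yne-2,3-dione
Product: 14 [(5Z)-5-(bromomethylidene)-4-{(3S)-3-methyl-4-oxo-3-[(trimethylsilyl)oxy]oct-7-ynoyl}-2-oxo-2,5-dihydrofuran-3-yl]methyl acetate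
Conditions: Cu(OTf)2 (10 mol %), 2,2′-(propane-2,2-diyl)bis[(4S)-4-tert-butyl-4,5-dihydrooxazole] (11 mol %), THF, −78 °C; non-aqueous work-up
Reagents that add atoms: none
Why: catalytic enantioselective Mukaiyama aldol addition to a chelated 1,2-diketone: the enol silane should attack the less hindered acetyl carbonyl on the face left open by the tert-butyl groups of the square-planar copper chelate, setting C10 as S, and silyl transfer gives the tertiary silyl ether.

Step 10
Reactants: 14 [(5Z)-5-(bromomethylidene)-4-{(3S)-3-methyl-4-oxo-3-[(trimethylsilyl)oxy]oct-7-ynoyl}-2-oxo-2,5-dihydrofuran-3-yl]methyl acetate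
Product: 15 [(5Z)-5-(bromomethylidene)-4-{(3S)-3-(5-methylfuran-2-yl)-3-[(trimethylsilyl)oxy]butanoyl}-2-oxo-2,5-dihydrofuran-3-yl]methyl acetate
Conditions: (Ph3P)AuNTf2 (3 mol %), CH2Cl2, rt
Reagents that add atoms: none
Why: gold-catalysed cycloisomerisation of a γ-alkynyl ketone (5-exo-dig attack of the carbonyl oxygen on the activated alkyne, then aromatisation) should give the 2-methyl-5-substituted furan without touching C10.

Step 11
Reactants: 15 [(5Z)-5-(bromomethylidene)-4-{(3S)-3-(5-methylfuran-2-yl)-3-[(trimethylsilyl)oxy]butanoyl}-2-oxo-2,5-dihydrofuran-3-yl]methyl acetate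
Product: 17 tetracyclic 7-oxanorbornane bromide with the C10 trimethylsilyl ether (oxygen bridge C1–O–C4, cyclohexenone ring A fused at C1–C6, C7 syn and lactone oxygen and C5–Br anti to the bridge, 4R,10S), via oxanorbornene cycloadduct 16 (not isolated)
Conditions: CH2Cl2, 13 kbar, 25 °C; then H2 (1 atm), RhCl(PPh3)3 (5 mol %), PhMe, 25 °C
Reagents that add atoms: none
Why: intramolecular Diels–Alder reaction of the furan (pressure-driven, tether necessarily exo) forms C4–C5 and the temporary C1–C6 bond, the C10 centre choosing the furan face by holding its siloxy group in the furan plane and its methyl group anti to the incoming dienophile (inside-alkoxy arrangement), which sets C1 and C4 (4R); chemoselective hydrogenation of the strained C2=C3 alkene then blocks cycloreversion.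

Step 12
Reactants: 17 tetracyclic 7-oxanorbornane bromide with the C10 trimethylsilyl ether
Product: 18 tetracyclic 7-oxanorbornane bromide with the C10 acetate (otherwise as 17)
Conditions: Ac2O, Sc(OTf)3 (2 mol %), MeCN, −20 °C
Reagents that add atoms: acetic anhydride, CC(=O)OC(C)=O
Why: Sc(OTf)3-catalysed acylation exchanges the hindered tertiary silyl ether directly for the acetate, which is now safe because the furan that would have made it a labile furfuryl ester is gone.

Step 13
Reactants: 18 tetracyclic 7-oxanorbornane bromide with the C10 acetate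
Product: 21 (1S,4R,5E,10S)-10,13-diacetoxy-1-hydroxy-8-oxo-1,4-epoxygermacra-5,7(11)-dien-12,6-olide, via silyloxyfuran oxocarbenium triflate 19 (not isolated), via ylidene-butenolide oxocarbenium triflate 20 (not isolated)
Conditions: TMSOTf (1.2 equiv), 2,6-di-tert-butyl-4-methylpyridine (0.2 equiv), CH2Cl2, −78 → −20 °C; then H2O–THF, NaHCO3, 0 °C
Reagents that add atoms: water, O
Why: Proposed new method: silylation of the lactone carbonyl by TMSOTf turns the butenolide into an electron sink, and the anti-periplanar lone pair of the bridging oxygen pushes out the strained, doubly quaternary C1–C6 bond (a retro-vinylogous Mukaiyama aldol) to give the 2-silyloxyfuran 19 tethered to a cyclic oxocarbenium ion; the electron-rich silyloxyfuran then expels the furfuryl-type bromide from C5 as TMSBr to form the C5=C6 enol-lactone alkene (20), and water adds to the oxocarbenium ion to give the C1 hemiketal. The closest known reaction types are the Grob fragmentation of γ-leaving-group ethers and acetals through an oxocarbenium electrofuge and the elimination step of vinylogous-aldol routes to γ-ylidene butenolides. The nine-membered oxacycle (O, C1, C10, C9, C8, C7, C6, C5, C4) is not closed by bond formation but unveiled by excision of the transannular C1–C6 bond of the 7-oxanorbornane, a ring expansion that deletes the temporary cyclohexenone and the oxanorbornane in one event while the tetrahydrofuran persists. The only new stereocentre, C1, is fixed by the ring system, since a six-atom bridge can span the tetrahydrofuran only cis and the hemiketal can equilibrate to that form; for the same reason the alkene can form only with C4 and C7 cis (5E), and C4 and C10 pass through untouched. The neighbouring C10 acetate can cap the oxocarbenium ion as an acetoxonium ion, whose hydrolysis should return the tertiary acetate and the hemiketal hydroxyl. The step needs C–C heterolysis at C1–C6 to win over ionisation of the ether bridge and over loss of the C13 acetate: the bridging oxygen between two quaternary carbons is shielded from the bulky silyl Lewis acid while the carbonyl is not, C1–C6 is the only bond flanked by an oxygen donor and the butenolide acceptor and carries the oxanorbornane strain, and bromide is a far better nucleofuge than acetate.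

Step 14
Reactants: 21 (1S,4R,5E,10S)-10,13-diacetoxy-1-hydroxy-8-oxo-1,4-epoxygermacra-5,7(11)-dien-12,6-olide
Product: 22 (1S,4R,5E,8R,10S)-10,13-diacetoxy-1,8-dihydroxy-1,4-epoxygermacra-5,7(11)-dien-12,6-olide (CNP0203479.1)
Conditions: (S)-2-methyl-CBS-oxazaborolidine (0.5 equiv), catecholborane, PhMe–CH2Cl2, −78 °C; then MeOH, aq. NaHCO3
Reagents that add atoms: none
Why: Corey–Bakshi–Shibata reduction: the ketone flanked by the butenolide sp2 carbon (large) and a methylene (small) should be reduced in 1,2-fashion under reagent control to the 8R alcohol, leaving lactone, acetates and hemiketal alone.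

**Compound list**
1 | pentane-2,4-dione | CC(=O)CC(C)=O | starting material
2 | 1,3-dichloropropan-2-one | ClCC(=O)CCl | starting material
3 | 1-[4-(chloromethyl)-2-methylfuran-3-yl]ethan-1-one | CC(=O)c1c(C)occ1CCl | intermediate
4 | (4-acetyl-5-methylfuran-3-yl)methyl acetate | CC(=O)OCc1coc(C)c1C(C)=O | intermediate
5 | (4-acetyl-5-hydroxy-5-methyl-2-oxo-2,5-dihydrofuran-3-yl)methyl acetate (racemic) | CC(=O)OCC1=C(C(C)=O)C(C)(O)OC1=O | intermediate
6 | (4-acetyl-5-methylidene-2-oxo-2,5-dihydrofuran-3-yl)methyl acetate | CC(=O)OCC1=C(C(C)=O)C(=C)OC1=O | intermediate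
7 | [4-acetyl-5-bromo-5-(bromomethyl)-2-oxo-2,5-dihydrofuran-3-yl]methyl acetate (racemic, not isolated) | CC(=O)OCC1=C(C(C)=O)C(Br)(CBr)OC1=O | intermediate
8 | [(5Z)-4-acetyl-5-(bromomethylidene)-2-oxo-2,5-dihydrofuran-3-yl]methyl acetate | CC(=O)OCC1=C(C(C)=O)/C(=C/Br)OC1=O | intermediate
9 | [(5Z)-5-(bromomethylidene)-2-oxo-4-{1-[(trimethylsilyl)oxy]ethenyl}-2,5-dihydrofuran-3-yl]methyl acetate | CC(=O)OCC1=C(C(=C)O[Si](C)(C)C)/C(=C/Br)OC1=O | intermediate
10 | 3,3-dimethoxybutan-2-one | CC(=O)C(C)(OC)OC | starting material
11 | 3-bromoprop-1-yne | C#CCBr | starting material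
12 | 6,6-dimethoxyhept-1-yn-5-one | C#CCCC(=O)C(C)(OC)OC | intermediate
13 | hept-6-yne-2,3-dione | C#CCCC(=O)C(C)=O | intermediate
14 | [(5Z)-5-(bromomethylidene)-4-{(3S)-3-methyl-4-oxo-3-[(trimethylsilyl)oxy]oct-7-ynoyl}-2-oxo-2,5-dihydrofuran-3-yl]methyl acetate | CC(=O)OCC1=C(C(=O)C[C@](C)(O[Si](C)(C)C)C(=O)CCC#C)/C(=C/Br)OC1=O | intermediate
15 | [(5Z)-5-(bromomethylidene)-4-{(3S)-3-(5-methylfuran-2-yl)-3-[(trimethylsilyl)oxy]butanoyl}-2-oxo-2,5-dihydrofuran-3-yl]methyl acetate | CC(=O)OCC1=C(C(=O)C[C@](C)(O[Si](C)(C)C)c2ccc(C)o2)/C(=C/Br)OC1=O | intermediate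
16 | oxanorbornene cycloadduct: C1–O–C4 bridge, C2=C3 alkene, cyclohexenone ring A fused at C1–C6, C7 syn and lactone oxygen and C5–Br anti to the bridge, C10 trimethylsilyl ether, 4R,10S (not isolated) | CC(=O)OCC1=C2C(=O)C[C@](C)(O[Si](C)(C)C)[C@@]34C=C[C@@](C)(O3)[C@H](Br)[C@@]24OC1=O | intermediate
17 | tetracyclic 7-oxanorbornane bromide, C10 trimethylsilyl ether (16 with C2–C3 saturated) | CC(=O)OCC1=C2C(=O)C[C@](C)(O[Si](C)(C)C)[C@@]34CC[C@@](C)(O3)[C@H](Br)[C@@]24OC1=O | intermediate
18 | tetracyclic 7-oxanorbornane bromide, C10 acetate | CC(=O)OCC1=C2C(=O)C[C@](C)(OC(C)=O)[C@@]34CC[C@@](C)(O3)[C@H](Br)[C@@]24OC1=O | intermediate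
19 | 2-(trimethylsilyloxy)furan tethered in the nine-membered ring to the C1 oxocarbenium ion, C5 bromide, triflate salt (not isolated) | C[Si](C)(C)Oc1oc2c(c1COC(C)=O)C(=O)C[C@](C)(OC(C)=O)C3=[O+][C@](C)(CC3)[C@@H]2Br.[O-]S(=O)(=O)C(F)(F)F | intermediate
20 | bridged C1 oxocarbenium ion carrying the C5=C6 ylidene butenolide, triflate salt (not isolated) | CC(=O)OCC1=C2/C(=C\[C@@]3(C)CCC(=[O+]3)[C@@](C)(OC(C)=O)CC2=O)OC1=O.[O-]S(=O)(=O)C(F)(F)F | intermediate
21 | (1S,4R,5E,10S)-10,13-diacetoxy-1-hydroxy-8-oxo-1,4-epoxygermacra-5,7(11)-dien-12,6-olide | CC(=O)OCC1=C2/C(=C\[C@@]3(C)CC[C@](O)(O3)[C@@](C)(OC(C)=O)CC2=O)OC1=O | intermediate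
22 | (1S,4R,5E,8R,10S)-10,13-diacetoxy-1,8-dihydroxy-1,4-epoxygermacra-5,7(11)-dien-12,6-olide (CNP0203479.1) | CC(=O)OCC1=C2/C(=C\[C@@]3(C)CC[C@](O)(O3)[C@@](C)(OC(C)=O)C[C@H]2O)OC1=O | target

**Step count:** 14 steps in total; longest linear sequence 12 steps (steps 1–6 and 9–14).

**Steps most likely to fail**

Step 13 (proposed new method). At risk: ionisation of the ether bridge (C–O instead of C–C heterolysis) or loss of the allylic C13 acetate from the silyloxyfuran could outrun the wanted fragmentation. The fallback sets out from 18 and returns at 21 by known chemistry. The ether bridge is opened on purpose with iodotrimethylsilane (CH2Cl2, −40 °C; NaHCO3 work-up), the C10 acetate assisting C1–O cleavage through an acetoxonium ion. This should give the ring-opened tertiary C1 alcohol with C4 held as its trimethylsilyl ether F1. Alkoxy-radical β-scission of the C1 hydroxyl under hypoiodite conditions (PhI(OAc)2, I2, visible light, CH2Cl2) then cuts C1–C6; the stabilised C6 radical ejects the β-bromine atom, giving the ten-membered C1 ketone with the C5=C6 ylidene butenolide and the C4 silyl ether F2. Iodine and light should equilibrate the alkene geometry. HF·pyridine frees the C4 hydroxyl, which should close across the ring onto the C1 ketone to give 21.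

Step 11. At risk: the reversible cycloaddition may rest on the side of the open furan, and a single stereocentre may not differentiate the two furan faces well enough. The fallback sets out from 15 and returns at 17, adding a temporary second control element. (R)-2-methyl-CBS-oxazaborolidine with catecholborane should reduce the C8 ketone to the (8S) alcohol F3. Allylic 1,3-strain with the acetoxymethyl group then holds the tether on one face of the dienophile, in the same sense as the C10 siloxy group steers the furan (matched pair), and the sp3 carbon eases the forming ring. Cycloaddition under pressure and hydrogenation as in step 11 should give the saturated cycloadduct alcohol F4, and Dess–Martin periodinane oxidation returns 17.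

Step 14. At risk: hydride delivery to the wrong face of the C8 carbonyl in the flexible bridged ring, conjugate reduction of the cross-conjugated lactone, or β-elimination of the C10 acetate. The fallback sets out from 18 and returns at 22, setting the carbinol on the rigid tetracycle before the ring expansion. The same CBS reduction applied to 18 should give the (8R) alcohol F5, and TESOTf with 2,6-lutidine its triethylsilyl ether F6. The fragmentation conditions of step 13 should then give the silyl-protected hemiketal F7, and HF·pyridine releases 22.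

**Further compounds**
F1 | step 13 | ring-opened bicyclic lactone from 18: tertiary C1 alcohol (cis to the C10 acetate), C4 trimethylsilyl ether, C5 bromide, C1–C6 bond intact | CC(=O)OCC1=C2C(=O)C[C@](C)(OC(C)=O)[C@@]3(O)CC[C@@](C)(O[Si](C)(C)C)[C@H](Br)[C@@]23OC1=O
F2 | step 13 | (4R,5E,10S)-10,13-diacetoxy-1,8-dioxo-4-[(trimethylsilyl)oxy]germacra-5,7(11)-dien-12,6-olide | CC(=O)OCC1=C2/C(=C\[C@](C)(O[Si](C)(C)C)CCC(=O)[C@@](C)(OC(C)=O)CC2=O)OC1=O
F3 | step 11 | [(5Z)-5-(bromomethylidene)-4-{(1S,3S)-1-hydroxy-3-(5-methylfuran-2-yl)-3-[(trimethylsilyl)oxy]butyl}-2-oxo-2,5-dihydrofuran-3-yl]methyl acetate | CC(=O)OCC1=C([C@@H](O)C[C@](C)(O[Si](C)(C)C)c2ccc(C)o2)/C(=C/Br)OC1=O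
F4 | step 11 | (8S)-hydroxy analogue of 17 (C8 carbinol in place of the ketone) | CC(=O)OCC1=C2[C@@H](O)C[C@](C)(O[Si](C)(C)C)[C@@]34CC[C@@](C)(O3)[C@H](Br)[C@@]24OC1=O
F5 | step 14 | (8R)-hydroxy analogue of 18 | CC(=O)OCC1=C2[C@H](O)C[C@](C)(OC(C)=O)[C@@]34CC[C@@](C)(O3)[C@H](Br)[C@@]24OC1=O
F6 | step 14 | (8R)-triethylsilyl ether of F5 | CC(=O)OCC1=C2[C@H](O[Si](CC)(CC)CC)C[C@](C)(OC(C)=O)[C@@]34CC[C@@](C)(O3)[C@H](Br)[C@@]24OC1=O
F7 | step 14 | 8-O-triethylsilyl ether of 22 | CC(=O)OCC1=C2/C(=C\[C@@]3(C)CC[C@](O)(O3)[C@@](C)(OC(C)=O)C[C@H]2O[Si](CC)(CC)CC)OC1=O
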